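**Retrosynthetic overview**
- Key disconnection: the bond between the olefinic CH of the (E)-trisubstituted alkene and the neighbouring allylic CH2 of the chain that leads to the chromene. This gives chromenylethyl iodide 10 and stannylated dihydrofuran 22.
- Enabling feature: the butenolide ring oxygen O1 on butenolide C5 is homoallylic to that olefinic CH (O1–C5–CH2–C(CH3)=CH). Tying O1 to the CH carbon gives a temporary 4-methyl-2,3-dihydrofuran; its vinylic C–O bond is the leaving group of a copper-mediated 1,2-metallate shift that makes the C–C bond, opens the ring with inversion (E-olefin) and frees the future lactone oxygen.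
- Stereocentres: chromene C2 by BOXAX–Pd enantioselective Wacker cyclisation/methoxycarbonylation (step 4); butenolide C5 by asymmetric transfer hydrogenation of an ynone (step 10).
- Ring order: arene bought; pyran ring as chroman (step 4), then chromene (step 5); γ-lactone (step 10), then temporary dihydrofuran (step 12), opened in step 14; butenolide closed last by hydroalumination/iodination and carbonylative lactonisation (steps 15–16); desilylation (step 17).

Key step: step 14

Assumption: the sense of induction of the two catalytic asymmetric steps (4 and 10) is taken from the closest substrate classes (2-methylchroman-2-acetates; alkynyl ketones); if either proved opposite, the enantiomeric ligand would be used with nothing else changed.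

**Route**

Step 1
Reactants: 1 2-methylbenzene-1,4-diol
Product: 2 2-methyl-4-(triisopropylsilyloxy)phenol
Conditions: i-Pr3SiCl (1.0 equiv), imidazole, DMF, 0 °C
Reagents that add atoms: triisopropylsilyl chloride, CC(C)[Si](Cl)(C(C)C)C(C)C
Why: Silyl ether formation; the bulky chlorosilane should react at the hydroxyl remote from the ring methyl and leave the hindered hydroxyl, the later pyran oxygen, free.

Step 2
Reactants: 2 2-methyl-4-(triisopropylsilyloxy)phenol
Product: 3 2-iodo-6-methyl-4-(triisopropylsilyloxy)phenol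
Conditions: N-iodosuccinimide, TsOH·H2O (cat.), MeCN, 0 → 20 °C
Reagents that add atoms: N-iodosuccinimide, O=C1CCC(=O)N1I
Why: Electrophilic aromatic iodination directed ortho to the free phenol; the para position is blocked by the silyloxy group and the other ortho position by the methyl group.

Step 3
Reactants: 4 4-bromo-2-methylbut-1-ene; 3 2-iodo-6-methyl-4-(triisopropylsilyloxy)phenol
Product: 6 2-methyl-6-(3-methylbut-3-en-1-yl)-4-(triisopropylsilyloxy)phenol, via homoallylzinc bromide 5 (not isolated)
Conditions: 4, Zn dust, LiCl, THF, 25 °C; then 3, Pd(OAc)2 (2 mol %), SPhos (4 mol %), THF, 25 °C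
Reagents that add atoms: none
Why: Negishi cross-coupling of a primary alkylzinc bromide (from zinc insertion) with the aryl iodide; the Pd/SPhos system tolerates the free phenol and reductive elimination should outrun β-hydride elimination.

Step 4
Reactants: 6 2-methyl-6-(3-methylbut-3-en-1-yl)-4-(triisopropylsilyloxy)phenol
Product: 7 methyl [(2S)-2,8-dimethyl-6-(triisopropylsilyloxy)-3,4-dihydro-2H-chromen-2-yl]acetate
Conditions: Pd(OCOCF3)2 (5 mol %), (S,S)-Bn-BOXAX (20 mol %), p-benzoquinone (4 equiv), CO (1 atm), MeOH, 20 °C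
Reagents that add atoms: carbon monoxide, [C-]#[O+]; methanol, CO
Why: Enantioselective domino Wacker cyclisation/methoxycarbonylation: the BOXAX complex of divalent palladium controls the face of the 6-exo-trig oxypalladation that creates the quaternary C2, and the resulting alkylpalladium, which has no β-hydrogen, is intercepted by CO and methanol.

Step 5
Reactants: 7 methyl [(2S)-2,8-dimethyl-6-(triisopropylsilyloxy)-3,4-dihydro-2H-chromen-2-yl]acetate
Product: 8 methyl [(2R)-2,8-dimethyl-6-(triisopropylsilyloxy)-2H-chromen-2-yl]acetate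
Conditions: DDQ (1.3 equiv), 1,4-dioxane, 90 °C, dark
Reagents that add atoms: none
Why: Quinone (DDQ) dehydrogenation by hydride abstraction from benzylic C4, assisted by the ring oxygen, and loss of a C3 proton; C2 is quaternary, so neither further oxidation nor epimerisation is possible (the descriptor changes only by priority), and the chromene is kept from UV light from here on because photochemical ring opening would scramble C2.

Step 6
Reactants: 8 methyl [(2R)-2,8-dimethyl-6-(triisopropylsilyloxy)-2H-chromen-2-yl]acetate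
Product: 9 2-[(2R)-2,8-dimethyl-6-(triisopropylsilyloxy)-2H-chromen-2-yl]ethanol
Conditions: i-Bu2AlH (2.5 equiv), CH2Cl2, −78 → 0 °C; aq potassium sodium tartrate
Reagents that add atoms: none
Why: Hydride reduction of the ester to the primary alcohol; the aryl silyl ether, the chromene double bond and the stereocentre are inert.

Step 7
Reactants: 9 2-[(2R)-2,8-dimethyl-6-(triisopropylsilyloxy)-2H-chromen-2-yl]ethanol
Product: 10 (2R)-2-(2-iodoethyl)-2,8-dimethyl-6-(triisopropylsilyloxy)-2H-chromene
Conditions: PPh3, I2, imidazole, CH2Cl2, 0 → 20 °C (iodine added to the phosphine first)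
Reagents that add atoms: iodine, II
Why: Appel-type iodination of a primary alcohol by SN2 displacement of the oxyphosphonium group; pre-forming the phosphonium iodide keeps free iodine away from the chromene.

Step 8
Reactants: 11 5-bromo-2-methylpent-2-ene; 12 lithium acetylide–ethylenediamine complex
Product: 13 6-methylhept-5-en-1-yne
Conditions: DMSO, 15 → 20 °C
Reagents that add atoms: none
Why: SN2 alkylation of lithium acetylide with a primary bromide.

Step 9
Reactants: 13 6-methylhept-5-en-1-yne; 14 methyl 4-chloro-4-oxobutanoate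
Product: 15 methyl 10-methyl-4-oxoundec-9-en-5-ynoate
Conditions: PdCl2(PPh3)2 (2 mol %), CuI (4 mol %), Et3N, THF, 20 °C
Reagents that add atoms: none
Why: Acyl Sonogashira coupling of an acid chloride with a terminal alkyne gives the ynone; the methyl ester is untouched.

Step 10
Reactants: 15 methyl 10-methyl-4-oxoundec-9-en-5-ynoate
Product: 17 (5R)-5-(6-methylhept-5-en-1-yn-1-yl)oxolan-2-one, via hydroxy ester 16 (not isolated)
Conditions: RuCl[(R,R)-TsDPEN](p-cymene) (1 mol %), i-PrOH, 25 °C; then TsOH·H2O (cat.), CH2Cl2, 25 °C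
Reagents that add atoms: none
Why: Noyori asymmetric transfer hydrogenation of the alkynyl ketone sets the carbinol centre (the alkynyl group takes the place of the aryl group of aryl ketones in the hydride-transfer transition state, so the (R,R)-catalyst should give the (R)-carbinol), and acid-catalysed lactonisation then closes the γ-lactone without touching it.

Step 11
Reactants: 17 (5R)-5-(6-methylhept-5-en-1-yn-1-yl)oxolan-2-one
Product: 19 (5R)-3-methyl-5-(6-methylhept-5-en-1-yn-1-yl)oxolan-2-one, via lithium enolate 18 (not isolated)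
Conditions: LiN(i-Pr)2 (1.05 equiv), THF, −78 °C; MeI, −78 → −40 °C
Reagents that add atoms: iodomethane, CI
Why: Lactone enolate alkylation; the configuration of the new α-centre does not matter because that carbon becomes sp2 in the next step.

Step 12
Reactants: 19 (5R)-3-methyl-5-(6-methylhept-5-en-1-yn-1-yl)oxolan-2-one
Product: 21 diphenyl (2R)-4-methyl-2-(6-methylhept-5-en-1-yn-1-yl)-2,3-dihydrofuran-5-yl phosphate, via potassium enolate 20 (not isolated)
Conditions: KN(SiMe3)2, HMPA, THF, −78 °C; (PhO)2P(O)Cl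
Reagents that add atoms: diphenyl chlorophosphate, O=P(Cl)(Oc1ccccc1)Oc1ccccc1
Why: Enol phosphate formation by O-phosphorylation of the potassium lactone enolate gives the cyclic ketene acetal phosphate, that is the 4-methyl-2,3-dihydrofuran ring with a leaving group on C5.

Step 13
Reactants: 21 diphenyl (2R)-4-methyl-2-(6-methylhept-5-en-1-yn-1-yl)-2,3-dihydrofuran-5-yl phosphate
Product: 22 trimethyl[(5R)-3-methyl-5-(6-methylhept-5-en-1-yn-1-yl)-4,5-dihydrofuran-2-yl]stannane
Conditions: Me3SnSnMe3 (1.2 equiv), Pd(PPh3)4 (5 mol %), LiCl, THF, 65 °C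
Reagents that add atoms: hexamethylditin, C[Sn](C)(C)[Sn](C)(C)C
Why: Pd-catalysed stannylation of an enol phosphate (Stille-type coupling with a distannane: oxidative addition of zerovalent palladium into the vinylic C–O bond, transmetalation, reductive elimination) gives the α-alkoxyvinylstannane; the internal alkyne should not undergo distannylation under these conditions.

Step 14
Reactants: 10 (2R)-2-(2-iodoethyl)-2,8-dimethyl-6-(triisopropylsilyloxy)-2H-chromene; 22 trimethyl[(5R)-3-methyl-5-(6-methylhept-5-en-1-yn-1-yl)-4,5-dihydrofuran-2-yl]stannane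
Product: 28 (3E,6R)-1-[(2R)-2,8-dimethyl-6-(triisopropylsilyloxy)-2H-chromen-2-yl]-4,12-dimethyltrideca-3,11-dien-7-yn-6-ol, via alkyllithium 23 (not isolated), via alkylcopper 24 (not isolated), via lithiated dihydrofuran 25 (not isolated), via lithium cuprate 26 (not isolated), via alkenylcopper alkoxide 27 (not isolated)
Conditions: 10, t-BuLi (2.1 equiv), Et2O, −78 °C; CuBr·SMe2 (1.0 equiv), Me2S/Et2O, −78 → −40 °C; separate flask: 22 (1.3 equiv), MeLi, THF, −78 → −30 °C, cannula to the alkylcopper at −78 °C; warm to 20 °C; aq NH4Cl/NH3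
Reagents that add atoms: none
Why: Iodine–lithium exchange on 10 and transmetalation to copper give alkylcopper 24, tin–lithium exchange on 22 gives the α-lithiated cyclic enol ether 25 without deprotonating the acidic propargylic C2–H, and the two combine to the mixed lithium cuprate 26. On warming, the chromenylethyl group shifts from copper to the metal-bearing ring carbon C5 in the plane of the double bond and anti to the ring oxygen, which leaves as the C2 alkoxide (1,2-metallate rearrangement with inversion at C5), so the new C–C bond, the ring opening and the release of the future lactone oxygen are one event; the alkenylcopper 27 is then protonated with retention. The closest known reaction type is the copper-mediated 1,2-metallate rearrangement of 5-lithio-2,3-dihydrofurans with alkylcopper reagents that is used to build (E)-trisubstituted olefins of isoprenoid chains. No ring is closed (the temporary dihydrofuran is opened) and no new stereocentre is formed; C2 of the dihydrofuran and C2 of the chromene are spectators because no bond to either is broken. The selectivity needed is the olefin geometry: in the ring O1 and C3 are held cis across C4=C5, so inversion places the incoming chain trans to C3 and cis to the C4 methyl, which is the (E) geometry of the target. Chemoselectivity rests on the 4-methyl group, which suppresses the Fritsch–Buttenberg–Wiechell-type collapse of the lithiated ring to an alkynolate (no migrating hydrogen on C4), and on the internal alkyne and the bulky aryl silyl ether being inert to alkylcopper reagents.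

Step 15
Reactants: 28 (3E,6R)-1-[(2R)-2,8-dimethyl-6-(triisopropylsilyloxy)-2H-chromen-2-yl]-4,12-dimethyltrideca-3,11-dien-7-yn-6-ol
Product: 30 (3E,6R,7Z)-1-[(2R)-2,8-dimethyl-6-(triisopropylsilyloxy)-2H-chromen-2-yl]-8-iodo-4,12-dimethyltrideca-3,7,11-trien-6-ol, via cyclic alkenylalanate 29 (not isolated)
Conditions: NaAlH2(OCH2CH2OMe)2, THF, 0 → 20 °C; EtOAc; I2, THF, −78 °C
Reagents that add atoms: iodine, II
Why: Alkoxide-directed trans-hydroalumination of the propargylic alcohol places aluminium on the distal alkyne carbon in a five-membered alanate, and iodinolysis with retention gives the (Z)-γ-iodo allylic alcohol.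

Step 16
Reactants: 30 (3E,6R,7Z)-1-[(2R)-2,8-dimethyl-6-(triisopropylsilyloxy)-2H-chromen-2-yl]-8-iodo-4,12-dimethyltrideca-3,7,11-trien-6-ol
Product: 31 (5R)-5-[(2E)-5-[(2R)-2,8-dimethyl-6-(triisopropylsilyloxy)-2H-chromen-2-yl]-2-methylpent-2-en-1-yl]-3-(4-methylpent-3-en-1-yl)furan-2(5H)-one
Conditions: Pd(PPh3)4 (5 mol %), CO (1 atm), K2CO3, THF, 25 → 40 °C
Reagents that add atoms: carbon monoxide, [C-]#[O+]
Why: Pd-catalysed carbonylative lactonisation: oxidative addition of zerovalent palladium into the vinyl iodide, CO insertion and acylation of the cis hydroxyl close the butenolide without breaking the C–O bond at the stereocentre.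

Step 17
Reactants: 31 (5R)-5-[(2E)-5-[(2R)-2,8-dimethyl-6-(triisopropylsilyloxy)-2H-chromen-2-yl]-2-methylpent-2-en-1-yl]-3-(4-methylpent-3-en-1-yl)furan-2(5H)-one
Product: 32 2'-epi-tuberatolide B
Conditions: Bu4NF, AcOH (1:1), THF, 0 °C
Reagents that add atoms: none
Why: Fluoride desilylation of the aryl silyl ether, buffered with acetic acid so that the acidic γ-proton of the butenolide is not removed and C5 is not epimerised.

**Compound list**
1 | 2-methylbenzene-1,4-diol (methylhydroquinone) | Cc1cc(O)ccc1O | starting material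
2 | 2-methyl-4-(triisopropylsilyloxy)phenol | Cc1cc(O[Si](C(C)C)(C(C)C)C(C)C)ccc1O | intermediate
3 | 2-iodo-6-methyl-4-(triisopropylsilyloxy)phenol | Cc1cc(O[Si](C(C)C)(C(C)C)C(C)C)cc(I)c1O | intermediate
4 | 4-bromo-2-methylbut-1-ene | C=C(C)CCBr | starting material
5 | (3-methylbut-3-en-1-yl)zinc bromide | C=C(C)CC[Zn]Br | intermediate
6 | 2-methyl-6-(3-methylbut-3-en-1-yl)-4-(triisopropylsilyloxy)phenol | C=C(C)CCc1cc(O[Si](C(C)C)(C(C)C)C(C)C)cc(C)c1O | intermediate
7 | methyl [(2S)-2,8-dimethyl-6-(triisopropylsilyloxy)-3,4-dihydro-2H-chromen-2-yl]acetate | COC(=O)C[C@]1(C)CCc2cc(O[Si](C(C)C)(C(C)C)C(C)C)cc(C)c2O1 | intermediate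
8 | methyl [(2R)-2,8-dimethyl-6-(triisopropylsilyloxy)-2H-chromen-2-yl]acetate | COC(=O)C[C@]1(C)C=Cc2cc(O[Si](C(C)C)(C(C)C)C(C)C)cc(C)c2O1 | intermediate
9 | 2-[(2R)-2,8-dimethyl-6-(triisopropylsilyloxy)-2H-chromen-2-yl]ethanol | OCC[C@]1(C)C=Cc2cc(O[Si](C(C)C)(C(C)C)C(C)C)cc(C)c2O1 | intermediate
10 | (2R)-2-(2-iodoethyl)-2,8-dimethyl-6-(triisopropylsilyloxy)-2H-chromene | ICC[C@]1(C)C=Cc2cc(O[Si](C(C)C)(C(C)C)C(C)C)cc(C)c2O1 | intermediate
11 | 5-bromo-2-methylpent-2-ene | CC(C)=CCCBr | starting material
12 | lithium acetylide–ethylenediamine complex | [Li]C#C.NCCN | starting material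
13 | 6-methylhept-5-en-1-yne | CC(C)=CCCC#C | intermediate
14 | methyl 4-chloro-4-oxobutanoate | COC(=O)CCC(Cl)=O | starting material
15 | methyl 10-methyl-4-oxoundec-9-en-5-ynoate | COC(=O)CCC(=O)C#CCCC=C(C)C | intermediate
16 | methyl (4R)-4-hydroxy-10-methylundec-9-en-5-ynoate | CC(C)=CCCC#C[C@@H](CCC(=O)OC)O | intermediate
17 | (5R)-5-(6-methylhept-5-en-1-yn-1-yl)oxolan-2-one | CC(C)=CCCC#C[C@H]1CCC(=O)O1 | intermediate
18 | lithium enolate of 17 (lithium (5R)-5-(6-methylhept-5-en-1-yn-1-yl)-4,5-dihydrofuran-2-olate) | CC(C)=CCCC#C[C@H]1CC=C(O[Li])O1 | intermediate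
19 | (5R)-3-methyl-5-(6-methylhept-5-en-1-yn-1-yl)oxolan-2-one (both C3 epimers) | CC(C)=CCCC#C[C@H]1CC(C)C(=O)O1 | intermediate
20 | potassium enolate of 19 (potassium (5R)-3-methyl-5-(6-methylhept-5-en-1-yn-1-yl)-4,5-dihydrofuran-2-olate) | CC(C)=CCCC#C[C@H]1CC(C)=C(O[K])O1 | intermediate
21 | diphenyl (2R)-4-methyl-2-(6-methylhept-5-en-1-yn-1-yl)-2,3-dihydrofuran-5-yl phosphate | CC(C)=CCCC#C[C@H]1CC(C)=C(OP(=O)(Oc2ccccc2)Oc2ccccc2)O1 | intermediate
22 | trimethyl[(5R)-3-methyl-5-(6-methylhept-5-en-1-yn-1-yl)-4,5-dihydrofuran-2-yl]stannane | CC(C)=CCCC#C[C@H]1CC(C)=C([Sn](C)(C)C)O1 | intermediate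
23 | {2-[(2R)-2,8-dimethyl-6-(triisopropylsilyloxy)-2H-chromen-2-yl]ethyl}lithium | [Li]CC[C@]1(C)C=Cc2cc(O[Si](C(C)C)(C(C)C)C(C)C)cc(C)c2O1 | intermediate
24 | {2-[(2R)-2,8-dimethyl-6-(triisopropylsilyloxy)-2H-chromen-2-yl]ethyl}copper | [Cu]CC[C@]1(C)C=Cc2cc(O[Si](C(C)C)(C(C)C)C(C)C)cc(C)c2O1 | intermediate
25 | [(5R)-3-methyl-5-(6-methylhept-5-en-1-yn-1-yl)-4,5-dihydrofuran-2-yl]lithium | CC(C)=CCCC#C[C@H]1CC(C)=C([Li])O1 | intermediate
26 | lithium (chromenylethyl)(dihydrofuranyl)cuprate formed from 24 and 25 | [Li+].CC(C)=CCCC#C[C@H]1CC(C)=C(O1)[Cu-]CC[C@]2(C)C=Cc3cc(O[Si](C(C)C)(C(C)C)C(C)C)cc(C)c3O2 | intermediate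
27 | ring-opened (E)-alkenylcopper lithium alkoxide (copper on the olefinic carbon that becomes CH, cis to the CH2 bearing the carbinol) | CC(C)=CCCC#C[C@@H](C/C(C)=C(/CC[C@]1(C)C=Cc2cc(O[Si](C(C)C)(C(C)C)C(C)C)cc(C)c2O1)[Cu])O[Li] | intermediate
28 | (3E,6R)-1-[(2R)-2,8-dimethyl-6-(triisopropylsilyloxy)-2H-chromen-2-yl]-4,12-dimethyltrideca-3,11-dien-7-yn-6-ol | CC(C)=CCCC#C[C@@H](C/C(C)=C/CC[C@]1(C)C=Cc2cc(O[Si](C(C)C)(C(C)C)C(C)C)cc(C)c2O1)O | intermediate
29 | sodium cyclic alkenylalanate (five-membered O–Al–C=C–C ring, two 2-methoxyethoxy ligands on aluminium) | [Na+].COCCO[Al-]1(OCCOC)O[C@H](C/C(C)=C/CC[C@]2(C)C=Cc3cc(O[Si](C(C)C)(C(C)C)C(C)C)cc(C)c3O2)C=C1CCC=C(C)C | intermediate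
30 | (3E,6R,7Z)-1-[(2R)-2,8-dimethyl-6-(triisopropylsilyloxy)-2H-chromen-2-yl]-8-iodo-4,12-dimethyltrideca-3,7,11-trien-6-ol | CC(C)=CCC/C(I)=C/[C@@H](C/C(C)=C/CC[C@]1(C)C=Cc2cc(O[Si](C(C)C)(C(C)C)C(C)C)cc(C)c2O1)O | intermediate
31 | (5R)-5-[(2E)-5-[(2R)-2,8-dimethyl-6-(triisopropylsilyloxy)-2H-chromen-2-yl]-2-methylpent-2-en-1-yl]-3-(4-methylpent-3-en-1-yl)furan-2(5H)-one | CC(C)=CCCC1=C[C@@H](C/C(C)=C/CC[C@]2(C)C=Cc3cc(O[Si](C(C)C)(C(C)C)C(C)C)cc(C)c3O2)OC1=O | intermediate
32 | 2'-epi-tuberatolide B, (5R)-5-[(2E)-5-[(2R)-6-hydroxy-2,8-dimethyl-2H-chromen-2-yl]-2-methylpent-2-en-1-yl]-3-(4-methylpent-3-en-1-yl)furan-2(5H)-one | CC(C)=CCCC1=C[C@@H](C/C(C)=C/CC[C@]2(C)C=Cc3cc(O)cc(C)c3O2)OC1=O | target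

**Step count and risks**
Total: 17 steps. Longest linear sequence: 11 steps (steps 1–7, then 14–17); the dihydrofuran branch is steps 8–13.

Steps most likely to fail:

1. Step 14. What may go wrong: γ-elimination or premature protonation of the alkyllithium before it reaches copper, slow alkyl migration in the hindered 4-methyl cuprate, proton transfer from the propargylic position, or carbocupration of the alkyne by the alkenylcopper. Fallback (same bond by a B-alkyl Suzuki–Miyaura coupling): it sets out from 13 and 10 and comes back to the route at 28. Alkyne 13 is formylated (n-BuLi, DMF) to 7-methyloct-6-en-2-ynal F1, which is propargylated enantioselectively (allenylboronic acid pinacol ester, chiral phosphoric acid TRIP of the appropriate hand) to (4R)-10-methylundec-9-ene-1,5-diyn-4-ol F2. Zirconium-catalysed methylalumination of the terminal alkyne (AlMe3, Cp2ZrCl2) and iodinolysis give (1E,4R)-1-iodo-2,10-dimethylundeca-1,9-dien-5-yn-4-ol F3. Iodide 10 is converted (t-BuLi, then 9-methoxy-9-BBN) into the lithium chromenylethyl(methoxy)borate of 9-BBN F4, which is coupled with F3 (PdCl2(dppf), K3PO4, DMF) to give 28.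

2. Step 13. What may go wrong: sluggish oxidative addition into the tetrasubstituted enol phosphate, competing distannylation of the alkyne, or protodestannylation of the acid-sensitive α-alkoxyvinylstannane on purification. Fallback (no tin, direct metalation): it sets out from 19 and comes back to the route at 25 inside step 14. Lactone 19 is reduced (i-Bu2AlH, −78 °C) to the lactol (5R)-3-methyl-5-(6-methylhept-5-en-1-yn-1-yl)oxolan-2-ol F5, which is dehydrated (MsCl, Et3N, 0 → 40 °C) to (2R)-4-methyl-2-(6-methylhept-5-en-1-yn-1-yl)-2,3-dihydrofuran F6; oxygen-directed deprotonation at C5 with t-BuLi (THF, −78 °C, short contact time) then gives 25. This direct lithiation has to compete with removal of the propargylic C2–H, which is why it is the fallback and not the main route.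

3. Step 5. What may go wrong: over-oxidation of the electron-rich silyloxyarene or of the ring methyl group by the quinone, or incomplete conversion. Fallback (the C4 oxygen is carried from the start and removed by dehydration): it sets out from 2 and comes back to the route at 8. Phenol 2 is ortho-formylated (MgCl2, Et3N, paraformaldehyde) to 2-hydroxy-3-methyl-5-(triisopropylsilyloxy)benzaldehyde F7; methallylmagnesium chloride gives 2-(1-hydroxy-3-methylbut-3-en-1-yl)-6-methyl-4-(triisopropylsilyloxy)phenol F8. The Wacker cyclisation/methoxycarbonylation of step 4 then gives methyl [(2S)-4-hydroxy-2,8-dimethyl-6-(triisopropylsilyloxy)-3,4-dihydro-2H-chromen-2-yl]acetate F9 (C4 epimers), and acid-catalysed dehydration (TsOH, toluene, 60 °C) gives 8.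

**Further compounds**
F1 | step 14 | 7-methyloct-6-en-2-ynal | CC(C)=CCCC#CC=O
F2 | step 14 | (4R)-10-methylundec-9-ene-1,5-diyn-4-ol | CC(C)=CCCC#C[C@@H](CC#C)O
F3 | step 14 | (1E,4R)-1-iodo-2,10-dimethylundeca-1,9-dien-5-yn-4-ol | CC(C)=CCCC#C[C@@H](C/C(C)=C/I)O
F4 | step 14 | lithium 9-{2-[(2R)-2,8-dimethyl-6-(triisopropylsilyloxy)-2H-chromen-2-yl]ethyl}-9-methoxy-9-boratabicyclo[3.3.1]nonane | [Li+].CO[B-]1(CC[C@]2(C)C=Cc3cc(O[Si](C(C)C)(C(C)C)C(C)C)cc(C)c3O2)C2CCCC1CCC2
F5 | step 13 | (5R)-3-methyl-5-(6-methylhept-5-en-1-yn-1-yl)oxolan-2-ol | CC(C)=CCCC#C[C@H]1CC(C)C(O)O1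
F6 | step 13 | (2R)-4-methyl-2-(6-methylhept-5-en-1-yn-1-yl)-2,3-dihydrofuran | CC(C)=CCCC#C[C@H]1CC(C)=CO1
F7 | step 5 | 2-hydroxy-3-methyl-5-(triisopropylsilyloxy)benzaldehyde | Cc1cc(O[Si](C(C)C)(C(C)C)C(C)C)cc(C=O)c1O
F8 | step 5 | 2-(1-hydroxy-3-methylbut-3-en-1-yl)-6-methyl-4-(triisopropylsilyloxy)phenol | CC(=C)CC(O)c1cc(O[Si](C(C)C)(C(C)C)C(C)C)cc(C)c1O
F9 | step 5 | methyl [(2S)-4-hydroxy-2,8-dimethyl-6-(triisopropylsilyloxy)-3,4-dihydro-2H-chromen-2-yl]acetate | COC(=O)C[C@]1(C)CC(O)c2cc(O[Si](C(C)C)(C(C)C)C(C)C)cc(C)c2O1
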